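**Plan**

1. Retrosynthetic cuts: (i) the two C–O bonds of the cis hydroxy acetate, back to a cyclohexene C=C; (ii) both cyclopropane bonds at the cage CH bonded to the CH2OAc-bearing quaternary carbon, back to a diazoalkane and a spiro 2-methylcyclopent-2-enone; (iii) the enone C=C and the acyl–isopropenyl bond; (iv) the bond between the CMe2 carbon and the quaternary carbon that becomes the cage bridgehead, by a retro-Claisen shift to a ring C–O bond.
2. Enabling feature: the cage CH–OAc carbon, the bridgehead, the CMe2 carbon and the two oxygenated cyclohexane carbons form an O–C–C(quaternary)–CMe2–CH(O)–CH(O) chain. Without the diol this is a γ,δ-unsaturated carbonyl unit. The carbinol carbon is 1,5 to the cage C–O carbon through the ring CH2 and the CH2OAc-bearing carbon, so the allyl vinyl ether can be the silyl ketene acetal of a six-membered lactone.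
3. Forward ring order: δ-lactone (temporary ring) → cyclohexene by Claisen ring contraction → spiro cyclopentenone by ring-closing metathesis → cyclopropane and cage by intramolecular diazoalkane cycloaddition and N2 loss → oxygen pattern.
4. Stereochemistry: one Ipc2BCl aldol sets the carbinol carbon. It steers the quaternary carbon (anti radical addition on the lactone), is relayed to the bridgehead through the boat transition state of the Claisen step, and then disappears. The cage fixes its cyclopropane centres, the cage CH–OAc comes from open-face capture of a cyclopropylcarbinyl cation, and the diol face comes from a Woodward cis-hydroxylation.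

Key step: step 5

Remark: the (−)-Ipc2BCl enolate of the methyl ketone is assumed to attack the Re face of the aldehyde (the usual sense for methyl ketones); if the sense were opposite, (+)-Ipc2BCl would be used. Compounds 1, 2 and all reagents are taken as commercially available.

Step 1
Reactants: 1 1-[(tert-butyldiphenylsilyl)oxy]propan-2-one; 2 3-methylbut-2-enal
Product: 3 (R)-1-[(tert-butyldiphenylsilyl)oxy]-4-hydroxy-6-methylhept-5-en-2-one
Conditions: (−)-Ipc2BCl, Et3N, Et2O, 0 °C; then 2, −78 → −20 °C; then MeOH, pH 7 buffer, H2O2, 0 °C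
Reagents that add atoms: none
Why: Ipc2BCl-mediated boron aldol reaction of a methyl ketone, in which the bulky chloroborane/Et3N pair should enolise the methyl side, the enal reacts 1,2, and the Ipc ligands select the aldehyde face to set the (R)-carbinol centre.

Step 2
Reactants: 3 (R)-1-[(tert-butyldiphenylsilyl)oxy]-4-hydroxy-6-methylhept-5-en-2-one
Product: 5 (R)-4-{[(tert-butyldiphenylsilyl)oxy]methyl}-6-(2-methylprop-1-enyl)-5,6-dihydro-2H-pyran-2-one, via ylide ester 4 (not isolated)
Conditions: Ph3P=C=C=O, toluene, 110 °C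
Reagents that add atoms: ketenylidenetriphenylphosphorane, O=C=C=P(c1ccccc1)(c1ccccc1)c1ccccc1
Why: The alcohol adds to the ketene ylide to give the stabilised ylide ester, whose intramolecular Wittig reaction with the ketone closes the α,β-unsaturated δ-lactone (tandem addition–Wittig olefination; the ring forces the cis alkene).

Step 3
Reactants: 5 (R)-4-{[(tert-butyldiphenylsilyl)oxy]methyl}-6-(2-methylprop-1-enyl)-5,6-dihydro-2H-pyran-2-one
Product: 6 (4S,6R)-4-{[(tert-butyldiphenylsilyl)oxy]methyl}-4-(1,3-dioxolan-2-yl)-6-(2-methylprop-1-enyl)oxan-2-one (dioxolanyl trans, CH2OSi cis to the alkenyl group)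
Conditions: 1,3-dioxolane (excess), (Bu4N)4[W10O32] (2 mol%), MeCN, hν (365 nm), rt
Reagents that add atoms: 1,3-dioxolane, C1COCO1
Why: Decatungstate hydrogen-atom transfer gives the nucleophilic 1,3-dioxolan-2-yl radical, which should add to the β-carbon of the unsaturated lactone (Giese addition) axially and anti to the C6 alkenyl group, so the masked formyl group is trans to the alkenyl group at the new quaternary centre.

Step 4
Reactants: 6 (4S,6R)-4-{[(tert-butyldiphenylsilyl)oxy]methyl}-4-(1,3-dioxolan-2-yl)-6-(2-methylprop-1-enyl)oxan-2-one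
Product: 7 (4S,6R)-3-allyl-4-{[(tert-butyldiphenylsilyl)oxy]methyl}-4-(1,3-dioxolan-2-yl)-6-(2-methylprop-1-enyl)oxan-2-one (both C3 epimers)
Conditions: LiN(iPr)2, THF, −78 °C; allyl bromide, DMPU, −78 → −20 °C
Reagents that add atoms: allyl bromide, C=CCBr
Why: Alkylation of the lactone lithium enolate (the only enolisable position) with a reactive allylic halide; the C3 configuration is irrelevant because this carbon becomes trigonal in step 5.

Step 5
Reactants: 7 (4S,6R)-3-allyl-4-{[(tert-butyldiphenylsilyl)oxy]methyl}-4-(1,3-dioxolan-2-yl)-6-(2-methylprop-1-enyl)oxan-2-one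
Product: 10 1-allyl-6-{[(tert-butyldiphenylsilyl)oxy]methyl}-6-(1,3-dioxolan-2-yl)-2,2-dimethylcyclohex-3-ene-1-carboxylic acid (CO2H cis to dioxolanyl, trans to CH2OSi), via silyl ketene acetal 8 (not isolated), via trimethylsilyl ester 9 (not isolated)
Conditions: LiN(iPr)2, Me3SiCl, Et3N, THF, −78 °C → rt; toluene, 110 °C; then MeOH/H2O, rt
Reagents that add atoms: none
Why: Deprotonation at C3 and O-silylation give the cyclic silyl ketene acetal 8, in which C3 (the future cage bridgehead) and the CMe2 terminus of the 6-alkenyl group are the two ends of an allyl vinyl ether held inside one six-membered ring; the [3,3] shift breaks the ring O–C6 bond and forms the CMe2–C3 bond, giving silyl ester 9 and, after hydrolysis, acid 10. The closest known reaction type is the Ireland–Claisen rearrangement of lactone silyl ketene acetals (ring contraction of 6-alkenyl δ-lactones to cyclohex-3-ene carboxylic acids), a reaction class that is known to join two fully substituted carbons. The six-membered carbocycle is closed through a boat-shaped, bicyclo[2.2.2]octane-like transition state in which the two-carbon alkenyl bridge takes the place of the O–C(=O) bridge, and the new C=C is endocyclic and cis. The only new stereocentre, the quaternary carbon bearing CO2H and allyl, is controlled by C6: the alkenyl group can reach only its own face of the ketene acetal, whose geometry is fixed by the ring, so the carboxyl group ends cis to the dioxolanyl group and trans to the CH2OSi group on the neighbouring quaternary carbon. The step needs regioselective enolisation (C3–H is the only acidic C–H), absence of a competing sigmatropic path (the C3 allyl group and the ketene acetal form a 1,4-diene, which cannot shift) and tolerance of three contiguous fully substituted carbons, which the intramolecular ester-enolate Claisen transition state should supply.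

Step 6
Reactants: 10 1-allyl-6-{[(tert-butyldiphenylsilyl)oxy]methyl}-6-(1,3-dioxolan-2-yl)-2,2-dimethylcyclohex-3-ene-1-carboxylic acid
Product: 12 1-[1-allyl-6-{[(tert-butyldiphenylsilyl)oxy]methyl}-6-(1,3-dioxolan-2-yl)-2,2-dimethylcyclohex-3-en-1-yl]-2-methylprop-2-en-1-one, via acid chloride 11 (not isolated)
Conditions: Me2C=C(Cl)NMe2, CH2Cl2, 0 °C → rt; then CH2=C(CH3)MgBr, CuI (10 mol%), THF, −78 °C
Reagents that add atoms: isopropenylmagnesium bromide, CC(=C)[Mg]Br
Why: The α-chloroenamine converts the hindered acid to its chloride under neutral conditions (the acetal survives), and CuI-catalysed acylation of the alkenyl Grignard reagent should stop at the ketone because the acyl group is flanked by two quaternary carbons.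

Step 7
Reactants: 12 1-[1-allyl-6-{[(tert-butyldiphenylsilyl)oxy]methyl}-6-(1,3-dioxolan-2-yl)-2,2-dimethylcyclohex-3-en-1-yl]-2-methylprop-2-en-1-one
Product: 13 10-{[(tert-butyldiphenylsilyl)oxy]methyl}-10-(1,3-dioxolan-2-yl)-2,6,6-trimethylspiro[4.5]deca-2,7-dien-1-one (C1 carbonyl cis to the dioxolanyl group)
Conditions: second-generation Grubbs catalyst (5 mol%), CH2Cl2, 40 °C
Reagents that add atoms: none
Why: Ring-closing metathesis between the allyl group and the 1,1-disubstituted enone alkene closes the spiro-fused 2-methylcyclopent-2-enone with loss of ethene; the hindered cyclohexene alkene should not take part.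

Step 8
Reactants: 13 10-{[(tert-butyldiphenylsilyl)oxy]methyl}-10-(1,3-dioxolan-2-yl)-2,6,6-trimethylspiro[4.5]deca-2,7-dien-1-one
Product: 15 (E)-N-tosylhydrazone of 10-{[(tert-butyldiphenylsilyl)oxy]methyl}-2,6,6-trimethyl-1-oxospiro[4.5]deca-2,7-diene-10-carbaldehyde, via aldehyde 14 (not isolated)
Conditions: TsOH·H2O (cat.), acetone/H2O, 50 °C; then TsNHNH2, MeOH, rt
Reagents that add atoms: 4-methylbenzenesulfonohydrazide, Cc1ccc(cc1)S(=O)(=O)NN
Why: Acid-catalysed hydrolysis of the dioxolane and condensation of the neopentyl aldehyde with tosylhydrazine (hydrazone formation); the hindered conjugated ketone should not condense.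

Step 9
Reactants: 15 (E)-N-tosylhydrazone of 10-{[(tert-butyldiphenylsilyl)oxy]methyl}-2,6,6-trimethyl-1-oxospiro[4.5]deca-2,7-diene-10-carbaldehyde
Product: 18 tetracyclic cyclopropyl ketone (nortricyclane cage fused to the 3,3-dimethylcyclohexene; C=O between the bridgehead and the methyl-bearing cyclopropane carbon; CH2OSi on the other quaternary carbon), via diazoalkane 16 (not isolated), via pyrazoline 17 (not isolated)
Conditions: NaH, THF, 0 °C; toluene, 110 °C; then hν (350 nm), rt
Reagents that add atoms: none
Why: Bamford–Stevens fragmentation of the hydrazone salt gives the diazoalkane, which adds as a 1,3-dipole to the enone C=C held directly below it (the unactivated cyclohexene could only give a bicyclo[2.1.0]pentane), and the caged 1-pyrazoline loses N2 to close the cyclopropane; the three cyclopropane stereocentres are fixed by the cage geometry and the relative configuration set in step 5.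

Step 10
Reactants: 18 tetracyclic cyclopropyl ketone
Product: 19 tetracyclic alcohol with OH on the face toward the cyclohexene ring (carbinol epimer of the target configuration)
Conditions: NaBH4, MeOH/CH2Cl2, 0 °C
Reagents that add atoms: none
Why: Hydride reduction of the cyclopropyl ketone; hydride should enter from the open face over the cage CH2, because the other face is covered by the cyclohexene CH2, which places the hydroxyl toward the cyclohexene ring.

Step 11
Reactants: 19 tetracyclic alcohol with OH on the face toward the cyclohexene ring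
Product: 21 tetracyclic cage acetate with OAc on the face away from the cyclohexene ring (target configuration), CH2OSi retained, via mesylate 20 (not isolated)
Conditions: MsCl, Et3N, CH2Cl2, −20 °C; then KOAc, AcOH, 40 °C
Reagents that add atoms: potassium acetate, CC(=O)[O-].[K+]
Why: Sulfonylation and buffered acetolysis through the cyclopropylcarbinyl (nortricyclyl) cation; acetate should capture the cation from the open face, so the SN1 solvolysis is stereoconvergent and gives the target configuration whichever alcohol epimer enters.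

Step 12
Reactants: 21 tetracyclic cage acetate, silyl ether
Product: 23 tetracyclic diacetate alkene (cage OAc and CH2OAc), via primary alcohol 22 (not isolated)
Conditions: HF·pyridine, THF, 0 °C → rt; then Ac2O, DMAP (cat.), pyridine, rt
Reagents that add atoms: acetic anhydride, CC(=O)OC(C)=O
Why: Fluoride cleavage of the silyl ether (the acetate is stable to HF·pyridine) followed by acetylation of the primary alcohol.

Step 13
Reactants: 23 tetracyclic diacetate alkene
Product: 26 CNP0111873.1, via iodo acetate 24 (not isolated), via acetoxonium ion 25 (not isolated)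
Conditions: I2, AgOAc, AcOH, rt (dark); then H2O (1 equiv), 90 °C
Reagents that add atoms: silver acetate, CC(=O)[O-].[Ag+]; water, O
Why: Woodward cis-hydroxylation, in which the iodonium ion should form on the face anti to the axial methyl and axial CH2OAc groups, acetate opens it trans-diaxially at the carbon remote from CMe2, the neighbouring acetate displaces iodide (Ag+ assisted) to give the cis-fused acetoxonium ion, and water opens this to the cis hydroxy acetate on the more hindered face, the equatorial acetate/axial alcohol being the isomer expected at equilibrium under the hot acidic conditions because the axial site is flanked by two syn-axial carbons.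

**Compound list**

1 | 1-[(tert-butyldiphenylsilyl)oxy]propan-2-one | CC(=O)CO[Si](c1ccccc1)(c1ccccc1)C(C)(C)C | starting material
2 | 3-methylbut-2-enal | CC(C)=CC=O | starting material
3 | (R)-1-[(tert-butyldiphenylsilyl)oxy]-4-hydroxy-6-methylhept-5-en-2-one | CC(C)(C)[Si](c1ccccc1)(c1ccccc1)OCC(=O)C[C@@H](O)C=C(C)C | intermediate
4 | (R)-1-[(tert-butyldiphenylsilyl)oxy]-6-methyl-2-oxohept-5-en-4-yl (triphenylphosphoranylidene)acetate | CC(C)=C[C@@H](CC(=O)CO[Si](c1ccccc1)(c1ccccc1)C(C)(C)C)OC(=O)C=P(c1ccccc1)(c1ccccc1)c1ccccc1 | intermediate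
5 | (R)-4-{[(tert-butyldiphenylsilyl)oxy]methyl}-6-(2-methylprop-1-enyl)-5,6-dihydro-2H-pyran-2-one | O=C1C=C(CO[Si](c2ccccc2)(c2ccccc2)C(C)(C)C)C[C@H](C=C(C)C)O1 | intermediate
6 | (4S,6R)-4-{[(tert-butyldiphenylsilyl)oxy]methyl}-4-(1,3-dioxolan-2-yl)-6-(2-methylprop-1-enyl)oxan-2-one | O=C1C[C@](C2OCCO2)(CO[Si](c2ccccc2)(c2ccccc2)C(C)(C)C)C[C@H](C=C(C)C)O1 | intermediate
7 | (4S,6R)-3-allyl-4-{[(tert-butyldiphenylsilyl)oxy]methyl}-4-(1,3-dioxolan-2-yl)-6-(2-methylprop-1-enyl)oxan-2-one, C3 epimers | O=C1C(CC=C)[C@](C2OCCO2)(CO[Si](c2ccccc2)(c2ccccc2)C(C)(C)C)C[C@H](C=C(C)C)O1 | intermediate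
8 | cyclic trimethylsilyl ketene acetal of 7 (5-allyl-6-(trimethylsilyloxy)-3,4-dihydro-2H-pyran, C2 and C4 as in 7) | C=CCC1=C(O[Si](C)(C)C)O[C@@H](C=C(C)C)C[C@@]1(C2OCCO2)CO[Si](c2ccccc2)(c2ccccc2)C(C)(C)C | intermediate
9 | trimethylsilyl ester of acid 10 | CC(C)(C)[Si](c1ccccc1)(c1ccccc1)OC[C@]1(C2OCCO2)CC=CC(C)(C)[C@]1(C(=O)O[Si](C)(C)C)CC=C | intermediate
10 | 1-allyl-6-{[(tert-butyldiphenylsilyl)oxy]methyl}-6-(1,3-dioxolan-2-yl)-2,2-dimethylcyclohex-3-ene-1-carboxylic acid (CO2H cis to dioxolanyl) | CC(C)(C)[Si](c1ccccc1)(c1ccccc1)OC[C@]1(C2OCCO2)CC=CC(C)(C)[C@]1(C(O)=O)CC=C | intermediate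
11 | acid chloride of 10 | CC(C)(C)[Si](c1ccccc1)(c1ccccc1)OC[C@]1(C2OCCO2)CC=CC(C)(C)[C@]1(C(Cl)=O)CC=C | intermediate
12 | isopropenyl ketone from 10 (2-methylprop-2-en-1-one on the allyl-bearing quaternary carbon) | CC(C)(C)[Si](c1ccccc1)(c1ccccc1)OC[C@]1(C2OCCO2)CC=CC(C)(C)[C@]1(C(=O)C(C)=C)CC=C | intermediate
13 | 10-{[(tert-butyldiphenylsilyl)oxy]methyl}-10-(1,3-dioxolan-2-yl)-2,6,6-trimethylspiro[4.5]deca-2,7-dien-1-one | CC(C)(C)[Si](c1ccccc1)(c1ccccc1)OC[C@]1(C2OCCO2)CC=CC(C)(C)[C@]12CC=C(C)C2=O | intermediate
14 | 10-{[(tert-butyldiphenylsilyl)oxy]methyl}-2,6,6-trimethyl-1-oxospiro[4.5]deca-2,7-diene-10-carbaldehyde | CC(C)(C)[Si](c1ccccc1)(c1ccccc1)OC[C@]1(C=O)CC=CC(C)(C)[C@]12CC=C(C)C2=O | intermediate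
15 | (E)-N-tosylhydrazone of 14 | CC(C)(C)[Si](c1ccccc1)(c1ccccc1)OC[C@]1(/C=N/NS(=O)(=O)c2ccc(C)cc2)CC=CC(C)(C)[C@]12CC=C(C)C2=O | intermediate
16 | 10-(diazomethyl) analogue of 14 | CC(C)(C)[Si](c1ccccc1)(c1ccccc1)OC[C@]1(C=[N+]=[N-])CC=CC(C)(C)[C@]12CC=C(C)C2=O | intermediate
17 | caged 1-pyrazoline (N=N bridging the former diazo carbon and the methyl-bearing α-carbon of the ketone) | CC(C)(C)[Si](c1ccccc1)(c1ccccc1)OC[C@]12CC=CC(C)(C)[C@]13C[C@@H]1[C@H]2N=N[C@]1(C)C3=O | intermediate
18 | tetracyclic cyclopropyl ketone, CH2OSi on the quaternary carbon | CC(C)(C)[Si](c1ccccc1)(c1ccccc1)OC[C@]12CC=CC(C)(C)[C@]13C[C@@H]1[C@H]2[C@]1(C)C3=O | intermediate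
19 | tetracyclic alcohol, OH toward the cyclohexene ring | CC(C)(C)[Si](c1ccccc1)(c1ccccc1)OC[C@]12CC=CC(C)(C)[C@]13C[C@@H]1[C@H]2[C@]1(C)[C@@H]3O | intermediate
20 | methanesulfonate of 19 | CC(C)(C)[Si](c1ccccc1)(c1ccccc1)OC[C@]12CC=CC(C)(C)[C@]13C[C@@H]1[C@H]2[C@]1(C)[C@@H]3OS(C)(=O)=O | intermediate
21 | tetracyclic cage acetate (OAc away from the cyclohexene ring), silyl ether | CC(C)(C)[Si](c1ccccc1)(c1ccccc1)OC[C@]12CC=CC(C)(C)[C@]13C[C@@H]1[C@H]2[C@]1(C)[C@H]3OC(C)=O | intermediate
22 | primary alcohol from 21 | OC[C@]12CC=CC(C)(C)[C@]13C[C@@H]1[C@H]2[C@]1(C)[C@H]3OC(C)=O | intermediate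
23 | tetracyclic diacetate alkene | CC(=O)OC[C@]12CC=CC(C)(C)[C@]13C[C@@H]1[C@H]2[C@]1(C)[C@H]3OC(C)=O | intermediate
24 | trans-diaxial iodo acetate (axial OAc next to CH2, axial I next to CMe2) | CC(=O)OC[C@]12C[C@H](OC(C)=O)[C@@H](I)C(C)(C)[C@]13C[C@@H]1[C@H]2[C@]1(C)[C@H]3OC(C)=O | intermediate
25 | cis-fused 2-methyl-1,3-dioxolan-2-ylium ion | CC(=O)OC[C@]12C[C@@H]4O[C+](C)O[C@@H]4C(C)(C)[C@]13C[C@@H]1[C@H]2[C@]1(C)[C@H]3OC(C)=O | intermediate
26 | CNP0111873.1 | CC(=O)OC[C@]12C[C@H](O)[C@H](OC(C)=O)C(C)(C)[C@]13C[C@@H]1[C@H]2[C@]1(C)[C@H]3OC(C)=O | target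

**Totals**

Total step count: 13. Longest linear sequence: 13 steps (the route is linear from 1 and 2).

**Steps most likely to fail**

Step 5. The hindered tertiary C3–H may be enolised or silylated incompletely, and the crowded ketene acetal may decompose faster than it rearranges. The fallback sets out from 7 and avoids the enolate. Reduction with iBu2AlH (toluene, −78 °C) gives lactol F1. MsCl/Et3N gives the anomeric mesylate F2, which eliminates in the same flask to the 3,4-dihydro-2H-pyran F3. Heating (xylene, 160 °C) effects the neutral Claisen ring contraction of this cyclic enol ether, with the same boat topology and stereochemical outcome, to aldehyde F4. Isopropenylmagnesium bromide then gives carbinol F5, and Dess–Martin periodinane oxidises it to ketone 12, where the route is rejoined.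

Step 13. Opening of the iodonium ion between two syn-axial groups may be slow, the wrong face may react, or the acyl group may not settle on the equatorial oxygen. The fallback sets out from 22, isolated after the HF·pyridine stage of step 12. Osmylation with OsO4/TMEDA (CH2Cl2, −78 °C), delivered by hydrogen bonding from the axial CH2OH to its own face, gives osmate ester F6. Aqueous Na2SO3 releases triol F7. Ac2O/pyridine at 0 °C should acetylate the primary and the equatorial secondary hydroxyl and leave the axial one, giving 26.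

Step 3. Radical addition to the β,β-disubstituted carbon may be slow against hydrogen abstraction from the substrate, and facial selectivity at the new quaternary carbon may be poor. The fallback sets out from 5 and uses a polar formyl-anion equivalent. 2-Lithio-1,3-dithiane (THF/HMPA, −78 °C) adds 1,4 and anti to the C6 substituent to give dithiane F8. PhI(O2CCF3)2 with ethylene glycol in MeCN exchanges the dithiane for the dioxolane and returns to 6.

**Further compounds**

F1 | step 5 | lactol from 7 (3-allyl-oxan-2-ol, anomeric and C3 epimers) | OC1C(CC=C)[C@](C2OCCO2)(CO[Si](c2ccccc2)(c2ccccc2)C(C)(C)C)C[C@H](C=C(C)C)O1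
F2 | step 5 | anomeric mesylate of F1 | CS(=O)(=O)OC1C(CC=C)[C@](C2OCCO2)(CO[Si](c2ccccc2)(c2ccccc2)C(C)(C)C)C[C@H](C=C(C)C)O1
F3 | step 5 | 5-allyl-4-{[(tert-butyldiphenylsilyl)oxy]methyl}-4-(1,3-dioxolan-2-yl)-2-(2-methylprop-1-enyl)-3,4-dihydro-2H-pyran | C=CCC1=CO[C@@H](C=C(C)C)C[C@@]1(C2OCCO2)CO[Si](c2ccccc2)(c2ccccc2)C(C)(C)C
F4 | step 5 | 1-allyl-6-{[(tert-butyldiphenylsilyl)oxy]methyl}-6-(1,3-dioxolan-2-yl)-2,2-dimethylcyclohex-3-ene-1-carbaldehyde | CC(C)(C)[Si](c1ccccc1)(c1ccccc1)OC[C@]1(C2OCCO2)CC=CC(C)(C)[C@]1(C=O)CC=C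
F5 | step 5 | isopropenyl carbinol from F4 (carbinol epimers) | CC(C)(C)[Si](c1ccccc1)(c1ccccc1)OC[C@]1(C2OCCO2)CC=CC(C)(C)[C@]1(C(O)C(C)=C)CC=C
F6 | step 13 | osmate ester (TMEDA complex) of the cis-diol from 22 | OC[C@]12C[C@@H]4O[Os-2]5(=O)(=O)([N+](C)(C)CC[N+]5(C)C)O[C@@H]4C(C)(C)[C@]13C[C@@H]1[C@H]2[C@]1(C)[C@H]3OC(C)=O
F7 | step 13 | triol (CH2OH, cis-diol) with the cage acetate | OC[C@]12C[C@H](O)[C@H](O)C(C)(C)[C@]13C[C@@H]1[C@H]2[C@]1(C)[C@H]3OC(C)=O
F8 | step 3 | (4S,6R)-4-{[(tert-butyldiphenylsilyl)oxy]methyl}-4-(1,3-dithian-2-yl)-6-(2-methylprop-1-enyl)oxan-2-one | O=C1C[C@](C2SCCCS2)(CO[Si](c2ccccc2)(c2ccccc2)C(C)(C)C)C[C@H](C=C(C)C)O1
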